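**Retrosynthetic overview**
- Target ⇒ (S)-α-hydroxy aryl ketone. C1' comes from a chelation-controlled hydride delivery that gives the erythro diol.
- Ketone ⇒ 5-bromo-2,3-dihydrobenzofuran (used as its aryllithium) + (S)-lactic acid dimethylamide. C2' comes from the chiral pool.
- The dihydrofuran is the only ring formed. It is made in one operation by enantioselective oxidative [3+2] coupling of 4-bromoguaiacol with an (E)-propenylarene that already carries the 4-OMe group. The C3–C3a bond forms first (8–5' coupling of an iron-bound phenoxyl radical). O1–C2 then closes on the quinone-methide-type benzylic cation to give the trans ring.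
- Propenylarene ⇒ 3-hydroxy-4,5-dimethoxybenzaldehyde by Julia–Kocienski ethylidenation.

**Numbering:** benzofuran O1, C2, C3, C3a to C7a; side chain C1' (benzylic) and C2'; ring A is the C2 aryl group and ring B the benzo ring. The target is (2S,3S,1'R,2'S), with a trans ring and an erythro diol.

**Assumption:** the sense of induction in step 2 cannot be predicted, so the route is written for the enantiomer of the acid that delivers the (2S,3S) series. Both enantiomers are equally available and nothing else changes with the choice.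

**Abbreviations:** TRIP is 3,3'-bis(2,4,6-triisopropylphenyl)-1,1'-binaphthyl-2,2'-diyl hydrogen phosphate. HFIP is 1,1,1,3,3,3-hexafluoropropan-2-ol.

**Step 1**
Reactants: 1 (3-hydroxy-4,5-dimethoxybenzaldehyde); 2 (5-(ethylsulfonyl)-1-phenyl-1H-tetrazole)
Product: 4 (E)-2,3-dimethoxy-5-(prop-1-en-1-yl)phenyl acetate, via potassium phenolate 3 (not isolated)
Conditions: KN(SiMe3)2 (2.3 equiv), DME, −60 °C to rt; then Ac2O (2 equiv), rt; aq NH4Cl
Reagents that add atoms: acetic anhydride CC(=O)OC(C)=O
Why: Julia–Kocienski olefination, in which the potassiated sulfone adds to the aldehyde of the phenolate of 1, Smiles transfer of the tetrazole to oxygen and loss of SO2 and the tetrazololate give the alkene (electron-rich aryl aldehydes give mainly the (E)-isomer, about 10:1, with the minor isomer removed on silica), and phenolate 3 is acetylated in the same flask so that ring A can neither bind to iron nor be oxidised in step 2; no stereocenter is formed.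

**Step 2**
Reactants: 4 ((E)-2,3-dimethoxy-5-(prop-1-en-1-yl)phenyl acetate, 1.5 equiv); 5 (4-bromo-2-methoxyphenol, added slowly)
Product: 7 (2S,3S)-5-bromo-2-(3-hydroxy-4,5-dimethoxyphenyl)-7-methoxy-3-methyl-2,3-dihydrobenzofuran, via coupled acetate 6 (not isolated)
Conditions: Fe(ClO4)3 (5 mol %), TRIP (15 mol %, whichever enantiomer leads to 6), CaCO3 (10 mol %), t-BuOOt-Bu (1.5 equiv), HFIP/ClCH2CH2Cl 1:1, rt; silica plug, concentrate; then K2CO3 (0.2 equiv), MeOH, rt
Reagents that add atoms: none
Why: Proposed new method: 5 binds to trivalent iron as a chelating guaiacolate between the TRIP phosphate ligands and is oxidised there by the peroxide to an iron-bound phenoxyl radical, whose free ortho carbon (para is blocked by Br, which also makes 5 a poor nucleophile and so holds back homocoupling) is attacked by the methyl-bearing alkene carbon of the more nucleophilic, non-coordinating 4 on the face left open by the ligands, which sets C3; the benzylic radical is oxidised at once to the 4-methoxybenzyl cation (the O-methyl counterpart of the biosynthetic quinone methide) and the ring B oxygen closes on it anti to the methyl group, which sets C2 trans to C3; the closest known reaction types are the racemic FeCl3/peroxide oxidative [3+2] coupling of phenols with styrenes and the enantioselective oxidative coupling of 2-naphthols by chiral iron tris(phosphate) catalysts, and the acetate is then removed by base-catalysed transesterification.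

**Step 3**
Reactants: 7 ((2S,3S)-5-bromo-2-(3-hydroxy-4,5-dimethoxyphenyl)-7-methoxy-3-methyl-2,3-dihydrobenzofuran); 8 ((S)-2-hydroxy-N,N-dimethylpropanamide, 2.5 equiv)
Product: 12 (S)-2-hydroxy-1-[(2S,3S)-2-(3-hydroxy-4,5-dimethoxyphenyl)-7-methoxy-3-methyl-2,3-dihydrobenzofuran-5-yl]propan-1-one, via lithium alkoxide 9 (not isolated), via dilithio species 10 (not isolated), via lithium hemiaminal 11 (not isolated)
Conditions: 8, n-BuLi (1 equiv per 8), THF, −78 °C (second flask); 7, n-BuLi (2.1 equiv), THF, −78 °C; cannulate 9 in, −78 to −20 °C; cold aq NH4Cl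
Reagents that add atoms: none
Why: Bromine–lithium exchange followed by acyl substitution on a tertiary amide, in which exchange at −78 °C outruns any ring deprotonation, aryllithium 10 adds only once to 9 because hemiaminal 11 is held as a five-membered lithium chelate until the quench, and C2' is taken unchanged from (S)-lactic acid because the neighbouring alkoxide shuts off enolisation.

**Step 4**
Reactants: 12 ((S)-2-hydroxy-1-[(2S,3S)-2-(3-hydroxy-4,5-dimethoxyphenyl)-7-methoxy-3-methyl-2,3-dihydrobenzofuran-5-yl]propan-1-one)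
Product: 13 (1R,2S)-1-[(2S,3S)-2-(3-hydroxy-4,5-dimethoxyphenyl)-7-methoxy-3-methyl-2,3-dihydrobenzofuran-5-yl]propane-1,2-diol
Conditions: Zn(BH4)2 (3 equiv, stock solution in Et2O), Et2O/THF, −40 to 0 °C; aq NH4Cl
Reagents that add atoms: none
Why: Chelation-controlled reduction (Cram cyclic model), in which zinc ties the carbonyl oxygen and the C2' hydroxyl oxygen into a five-membered chelate and hydride enters from the face that carries the C2' hydrogen rather than the methyl group, which turns the (2'S)-ketone into the (1'R,2'S)-erythro diol (typically at least 10:1) while C2, C3 and C2' are untouched.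

**Compound list**
1 | 3-hydroxy-4,5-dimethoxybenzaldehyde | COc1cc(C=O)cc(O)c1OC | starting material
2 | 5-(ethylsulfonyl)-1-phenyl-1H-tetrazole | CCS(=O)(=O)c1nnnn1-c1ccccc1 | starting material
3 | potassium (E)-2,3-dimethoxy-5-(prop-1-en-1-yl)phenolate | C/C=C/c1cc(OC)c(OC)c([O-])c1.[K+] | intermediate
4 | (E)-2,3-dimethoxy-5-(prop-1-en-1-yl)phenyl acetate | C/C=C/c1cc(OC)c(OC)c(OC(C)=O)c1 | intermediate
5 | 4-bromo-2-methoxyphenol | COc1cc(Br)ccc1O | starting material
6 | (2S,3S)-2-(3-acetoxy-4,5-dimethoxyphenyl)-5-bromo-7-methoxy-3-methyl-2,3-dihydrobenzofuran | COc1cc([C@H]2Oc3c(OC)cc(Br)cc3[C@@H]2C)cc(OC(C)=O)c1OC | intermediate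
7 | (2S,3S)-5-bromo-2-(3-hydroxy-4,5-dimethoxyphenyl)-7-methoxy-3-methyl-2,3-dihydrobenzofuran | COc1cc([C@H]2Oc3c(OC)cc(Br)cc3[C@@H]2C)cc(O)c1OC | intermediate
8 | (S)-2-hydroxy-N,N-dimethylpropanamide | C[C@H](O)C(=O)N(C)C | starting material
9 | lithium (S)-1-(dimethylamino)-1-oxopropan-2-olate | C[C@H](O[Li])C(=O)N(C)C | intermediate
10 | O,C5-dilithio derivative of 7 (lithium phenolate, 5-lithio in place of 5-bromo; 2S,3S) | COc1cc([C@H]2Oc3c(OC)cc([Li])cc3[C@@H]2C)cc(O[Li])c1OC | intermediate
11 | trilithio hemiaminal from 10 and 9 (2S,3S,2'S; hemiaminal carbon undefined) | COc1cc([C@H]2Oc3c(OC)cc(C(O[Li])(N(C)C)[C@H](C)O[Li])cc3[C@@H]2C)cc(O[Li])c1OC | intermediate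
12 | (S)-2-hydroxy-1-[(2S,3S)-2-(3-hydroxy-4,5-dimethoxyphenyl)-7-methoxy-3-methyl-2,3-dihydrobenzofuran-5-yl]propan-1-one | COc1cc([C@H]2Oc3c(OC)cc(C(=O)[C@H](C)O)cc3[C@@H]2C)cc(O)c1OC | intermediate
13 | (1R,2S)-1-[(2S,3S)-2-(3-hydroxy-4,5-dimethoxyphenyl)-7-methoxy-3-methyl-2,3-dihydrobenzofuran-5-yl]propane-1,2-diol | COc1cc([C@H]2Oc3c(OC)cc([C@@H](O)[C@H](C)O)cc3[C@@H]2C)cc(O)c1OC | target

**Total step count:** 4.
**Longest linear sequence:** 4 steps (1 → 4 → 7 → 12 → 13).

**Steps most likely to fail**

**Step 2.**
- The enantioselectivity is unproven.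
- Homocoupling of 5 and acid-induced dimerisation of 4 compete with the cross-coupling.
- A moderate ee can be raised by recrystallising 7. Any (2R,3R) material that remains becomes a diastereomer of 12 after step 3 and can be removed there.
- Fallback: catalyst control is given up in favour of a classical resolution, setting out from 4 and 5 and coming back at 7. The coupling is run with achiral FeCl3 (10 mol %) and t-BuOOt-Bu in HFIP, which is the known racemic reaction. It gives 6 together with its mirror image, (2R,3R)-2-(3-acetoxy-4,5-dimethoxyphenyl)-5-bromo-7-methoxy-3-methyl-2,3-dihydrobenzofuran F1. Methanolysis with K2CO3 gives 7 together with (2R,3R)-5-bromo-2-(3-hydroxy-4,5-dimethoxyphenyl)-7-methoxy-3-methyl-2,3-dihydrobenzofuran F2. Acylation of the mixture with (1S)-camphanic chloride (Et3N, DMAP, CH2Cl2) gives the (1S,4R)-camphanate of 7 F3 and the (1S,4R)-camphanate of the (2R,3R)-phenol F4. These are separated by fractional crystallisation or chromatography, and K2CO3/MeOH on the first ester returns 7.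

**Step 3.**
- The aryllithium may add slowly to an amide that carries an α-alkoxide.
- The α-hydroxy ketone may partly racemise during the quench.
- Fallback: the acylation/reduction pair is replaced by an aldehyde addition under Felkin–Anh control, setting out from 7 and coming back at 13, so that 12 and step 4 are bypassed. Compound 7 is converted to 10 as before and transmetalated with ClTi(OiPr)3. It is then added at −78 °C to commercial (S)-2-(tert-butyldimethylsilyloxy)propanal. The non-chelating silyl ether directs anti addition and gives (1R,2S)-2-(tert-butyldimethylsilyloxy)-1-[(2S,3S)-2-(3-hydroxy-4,5-dimethoxyphenyl)-7-methoxy-3-methyl-2,3-dihydrobenzofuran-5-yl]propan-1-ol F5. TBAF in THF then gives 13.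

**Step 4.**
- Zinc phenolate formation or incomplete chelation could erode the anti:syn ratio.
- Fallback: substrate (chelate) control is replaced by catalyst control, setting out from 12 and coming back at 13. This is a Noyori-type asymmetric transfer hydrogenation with RuCl[(S,S)-TsDPEN](p-cymene) (1 mol %) and HCO2H/Et3N at 0 °C to rt. This catalyst delivers hydride to the face that gives (S)-1-phenylethanol from acetophenone. Here that face corresponds to (1'R), because the hydroxyalkyl group outranks the aryl group. No new compound is made.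

**Further compounds**
F1 | step 2 | (2R,3R)-2-(3-acetoxy-4,5-dimethoxyphenyl)-5-bromo-7-methoxy-3-methyl-2,3-dihydrobenzofuran | COc1cc([C@@H]2Oc3c(OC)cc(Br)cc3[C@H]2C)cc(OC(C)=O)c1OC
F2 | step 2 | (2R,3R)-5-bromo-2-(3-hydroxy-4,5-dimethoxyphenyl)-7-methoxy-3-methyl-2,3-dihydrobenzofuran | COc1cc([C@@H]2Oc3c(OC)cc(Br)cc3[C@H]2C)cc(O)c1OC
F3 | step 2 | (1S,4R)-camphanate of 7 | C[C@@]12CC[C@@](C1(C)C)(OC2=O)C(=O)Oc3cc([C@H]4Oc5c(OC)cc(Br)cc5[C@@H]4C)cc(OC)c3OC
F4 | step 2 | (1S,4R)-camphanate of the (2R,3R)-phenol | C[C@@]12CC[C@@](C1(C)C)(OC2=O)C(=O)Oc3cc([C@@H]4Oc5c(OC)cc(Br)cc5[C@H]4C)cc(OC)c3OC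
F5 | step 3 | (1R,2S)-2-(tert-butyldimethylsilyloxy)-1-[(2S,3S)-2-(3-hydroxy-4,5-dimethoxyphenyl)-7-methoxy-3-methyl-2,3-dihydrobenzofuran-5-yl]propan-1-ol | COc1cc([C@H]2Oc3c(OC)cc([C@@H](O)[C@H](C)O[Si](C)(C)C(C)(C)C)cc3[C@@H]2C)cc(O)c1OC
F0 | step 4 | none | none
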